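**Plan**
- Cuts: the pyran ring at O1–C2 (aryl ether) and at C3=C4 (metathesis); the side chain between its CH2 and the C(CH3)= carbon; in the cyclohexane, the bond between ring carbon C2′ (carries the exocyclic CH2) and ring carbon C3′ (the CH–CH3); the bond from the quaternary ring carbon C1′ to C2′.
- Enabling feature: C2′ is an sp2 ring carbon flanked by quaternary C1′ and secondary C3′. As a 1,1-disubstituted alkenyl anion it can bind a boron atom held on C3′; a boron-to-carbon 1,2-shift then joins C2′ to C3′ with retention, contracting a seven-membered boracycle to the six-membered ring and leaving C=CH2.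
- Forward order: C9 dienol chain, C–B centre, quaternary centre, cyclohexane (ring contraction), chain extension to a Z-allylic carbonate, aryl ether, pyran ring by metathesis, desilylation.
- Stereochemistry: all three centres by catalyst control. C3′ comes from copper-catalysed Markovnikov hydroboration and is carried through the 1,2-shift; C1′ from NHC–copper allylic substitution; chromene C2 from palladium-catalysed asymmetric allylic etherification.

Key step: step 6

Remark: compounds 1, 12 and 18 are taken as commercial; in steps 2, 4 and 15 the ligand enantiomer is assumed to be chosen so that the configuration named is the one formed.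

**Step 1**
Reactants: 1 hept-1-en-6-yne
Product: 3 (2E)-3-methylocta-2,7-dien-1-ol, via alkenylalane 2 (not isolated)
Conditions: Me3Al, Cp2ZrCl2 (cat.), CH2Cl2, 0 °C to rt; then (CH2O)n, THF, rt; aq. HCl
Reagents that add atoms: trimethylaluminium (C[Al](C)C); formaldehyde as paraformaldehyde (C=O)
Why: Negishi zirconium-catalysed carboalumination adds CH3–Al syn across the terminal alkyne (CH3 to the internal carbon) and alkenylalane 2 is hydroxymethylated with retention, so the E trisubstituted allylic alcohol forms while the unactivated terminal alkene is left alone.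

**Step 2**
Reactants: 3 (2E)-3-methylocta-2,7-dien-1-ol
Product: 4 (2E,7R)-3-methyl-7-(4,4,5,5-tetramethyl-1,3,2-dioxaborolan-2-yl)oct-2-en-1-ol
Conditions: CuCl (cat.), 5,8-bis(trimethylsilyl)-QuinoxP* (cat., enantiomer giving 7R), KOt-Bu (cat.), B2pin2, MeOH, THF, 0 °C
Reagents that add atoms: bis(pinacolato)diboron (CC1(C)OB(OC1(C)C)B1OC(C)(C)C(C)(C)O1)
Why: Copper-catalysed Markovnikov protoboration (borylcupration of the terminal alkene, then protonation by methanol) places boron on the internal carbon and sets the 7R centre by ligand control; the trisubstituted alkene is too hindered to react.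

**Step 3**
Reactants: 4 (2E,7R)-3-methyl-7-(4,4,5,5-tetramethyl-1,3,2-dioxaborolan-2-yl)oct-2-en-1-ol
Product: 5 diethyl (2E,7R)-3-methyl-7-(4,4,5,5-tetramethyl-1,3,2-dioxaborolan-2-yl)oct-2-en-1-yl phosphate
Conditions: ClP(O)(OEt)2, Et3N, DMAP (cat.), CH2Cl2, 0 °C
Reagents that add atoms: diethyl chlorophosphate (CCOP(Cl)(=O)OCC)
Why: Routine O-phosphorylation of a primary allylic alcohol; the secondary pinacol boronate is inert.

**Step 4**
Reactants: 5 diethyl (2E,7R)-3-methyl-7-(4,4,5,5-tetramethyl-1,3,2-dioxaborolan-2-yl)oct-2-en-1-yl phosphate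
Product: 6 trimethyl[(3R,7R)-3-ethenyl-3-methyl-7-(4,4,5,5-tetramethyl-1,3,2-dioxaborolan-2-yl)oct-1-en-2-yl]silane
Conditions: HC≡CSiMe3, i-Bu2AlH, hexanes, 55 °C (forms i-Bu2Al[C(SiMe3)=CH2]); then 5, CuCl2·2H2O (cat.), chiral sulfonate-bearing imidazolinium salt (NHC precursor, cat., enantiomer giving 3R), THF, −15 °C
Reagents that add atoms: ethynyltrimethylsilane (C#C[Si](C)(C)C)
Why: NHC–copper-catalysed enantioselective allylic substitution (SN2′) with a vinylaluminium reagent delivers the alkenyl group to the γ-carbon anti to the phosphate inside the chiral pocket, creating the 3R quaternary centre and the ethenyl group by catalyst control, with the remote boronate as a spectator.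

**Step 5**
Reactants: 6 trimethyl[(3R,7R)-3-ethenyl-3-methyl-7-(4,4,5,5-tetramethyl-1,3,2-dioxaborolan-2-yl)oct-1-en-2-yl]silane
Product: 7 2-[(2R,6R)-6-ethenyl-7-iodo-6-methyloct-7-en-2-yl]-4,4,5,5-tetramethyl-1,3,2-dioxaborolane
Conditions: NIS, MeCN, 0 °C to rt, dark
Reagents that add atoms: N-iodosuccinimide (O=C1CCC(=O)N1I)
Why: Electrophilic ipso-iododesilylation of the vinylsilane (β-silyl cation) gives the 2-iodoalkene without touching the boronate or the monosubstituted alkene.

**Step 6**
Reactants: 7 2-[(2R,6R)-6-ethenyl-7-iodo-6-methyloct-7-en-2-yl]-4,4,5,5-tetramethyl-1,3,2-dioxaborolane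
Product: 11 (1R,3R)-1-ethenyl-1,3-dimethyl-2-methylidenecyclohexane, via alkenyllithium 8 (not isolated), via cyclic lithium alkenylboronate 9 (not isolated), via iodomethyl boronic ester 10 (not isolated)
Conditions: t-BuLi (2.05 equiv), THF/Et2O, −95 to −78 °C, high dilution; then I2, MeOH/THF, −78 °C; then NaOMe, MeOH, −78 °C to rt; product kept as a pentane solution (volatile)
Reagents that add atoms: none
Why: Proposed new method: iodine–lithium exchange gives alkenyllithium 8, whose carbanionic carbon adds to the tethered boron to give the seven-membered cyclic alkenyl boronate 9; iodine then activates the exocyclic C=CH2 of 9 as an iodonium ion, the secondary alkyl group migrates antiperiplanar to it from boron to the alkenyl carbon (1,2-metallate shift) to give 10, and methoxide-induced anti elimination of boron and iodide leaves the exocyclic methylene. The closest known reaction types are the Zweifel olefination of secondary pinacol boronic esters with α-substituted vinyllithiums and the electrophile-induced ring-contracting 1,2-metallate rearrangement of cyclic alkenyl boronate complexes; a ring-closing Zweifel olefination through a tethered alkenyllithium has not been shown. The cyclohexane arises by ring contraction of the seven-membered boracycle (formed by intramolecular attack of carbon on three-coordinate boron) to the six-membered carbocycle, not by a direct C–C cyclisation. No new stereocentre is made: the boron-bearing carbon migrates with retention and carries its R configuration into the ring as C3, the quaternary centre is a spectator, and the transient boron-bearing centre of 10 is lost in the elimination. The step needs exchange at the C–I bond to outrun addition of t-BuLi to the hindered secondary boronate (alkenyl iodide, very low temperature), ring closure to beat oligomerisation (dilution and the gem-disubstituted quaternary carbon in the tether), carbon rather than pinacol oxygen to migrate (the ring carbon is the only other carbon ligand on boron), and iodine to attack the electron-rich ate-complex alkene rather than the isolated ethenyl group.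

**Step 7**
Reactants: 12 but-2-yn-1-ol
Product: 14 (2Z)-3-iodobut-2-en-1-ol, via cyclic alkenylalanate 13 (not isolated)
Conditions: NaAlH2(OCH2CH2OMe)2, Et2O, 0 °C to rt; then I2, THF, −78 °C
Reagents that add atoms: iodine (II)
Why: Hydroxyl-directed trans-hydroalumination of the propargylic alcohol places aluminium at C3 in cyclic alanate 13, and iodinolysis with retention gives the Z vinyl iodide.

**Step 8**
Reactants: 11 (1R,3R)-1-ethenyl-1,3-dimethyl-2-methylidenecyclohexane; 14 (2Z)-3-iodobut-2-en-1-ol
Product: 16 (2Z)-5-[(1R,3R)-1,3-dimethyl-2-methylidenecyclohexyl]-3-methylpent-2-en-1-ol, via alkylborane 15 (not isolated)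
Conditions: 9-BBN dimer, THF, rt; then 14, PdCl2(dppf) (cat.), AsPh3 (cat.), Cs2CO3, DMF/H2O, rt
Reagents that add atoms: none
Why: 9-BBN hydroborates the monosubstituted ethenyl group anti-Markovnikov in preference to the doubly α-branched exocyclic 1,1-disubstituted alkene, and primary alkylborane 15 undergoes B-alkyl Suzuki–Miyaura coupling with the vinyl iodide with retention of the Z geometry.

**Step 9**
Reactants: 16 (2Z)-5-[(1R,3R)-1,3-dimethyl-2-methylidenecyclohexyl]-3-methylpent-2-en-1-ol
Product: 17 (2Z)-5-[(1R,3R)-1,3-dimethyl-2-methylidenecyclohexyl]-3-methylpent-2-en-1-yl methyl carbonate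
Conditions: ClCO2Me, pyridine, CH2Cl2, 0 °C
Reagents that add atoms: methyl chloroformate (COC(Cl)=O)
Why: Routine carbonate formation activates the allylic alcohol for ionisation by zerovalent palladium.

**Step 10**
Reactants: 18 2-methoxy-1,4-benzoquinone
Product: 19 5-methoxybenzene-1,2,4-triyl triacetate
Conditions: Ac2O, H2SO4 (cat.), rt to 40 °C
Reagents that add atoms: acetic anhydride (CC(=O)OC(C)=O)
Why: Thiele–Winter acetoxylation: acid-catalysed conjugate addition of acetate to the unsubstituted enone carbon C5 of the quinone, then enolisation and acetylation, gives the 1,2,4,5-tetraoxygenated arene.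

**Step 11**
Reactants: 19 5-methoxybenzene-1,2,4-triyl triacetate
Product: 20 5-methoxybenzene-1,2,4-triol
Conditions: HCl (cat.), degassed MeOH, reflux, Ar; used directly
Reagents that add atoms: none
Why: Acid-catalysed transesterification removes the three aryl acetates under non-oxidising conditions.

**Step 12**
Reactants: 20 5-methoxybenzene-1,2,4-triol
Product: 21 2,2-di-tert-butyl-6-methoxy-1,3,2-benzodioxasilol-5-ol
Conditions: t-Bu2Si(OTf)2 (1.0 equiv, slow addition), 2,6-lutidine, DMF, 0 °C
Reagents that add atoms: di-tert-butylsilyl bis(trifluoromethanesulfonate) (CC(C)(C)[Si](OS(=O)(=O)C(F)(F)F)(OS(=O)(=O)C(F)(F)F)C(C)(C)C)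
Why: Cyclic silylene protection: the bis-electrophilic silyl ditriflate bridges the two adjacent hydroxyls as a five-membered ring and leaves the isolated hydroxyl next to the methoxy group free.

**Step 13**
Reactants: 21 2,2-di-tert-butyl-6-methoxy-1,3,2-benzodioxasilol-5-ol
Product: 22 2,2-di-tert-butyl-4-iodo-6-methoxy-1,3,2-benzodioxasilol-5-ol
Conditions: NIS, MeCN, 0 °C
Reagents that add atoms: N-iodosuccinimide (O=C1CCC(=O)N1I)
Why: Electrophilic aromatic iodination goes ortho to the free hydroxyl (its para position is blocked), at the carbon between OH and the silylene oxygen.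

**Step 14**
Reactants: 22 2,2-di-tert-butyl-4-iodo-6-methoxy-1,3,2-benzodioxasilol-5-ol
Product: 23 2,2-di-tert-butyl-4-ethenyl-6-methoxy-1,3,2-benzodioxasilol-5-ol
Conditions: Bu3SnCH=CH2, Pd(PPh3)4 (cat.), toluene, 100 °C
Reagents that add atoms: tributyl(ethenyl)stannane (CCCC[Sn](CCCC)(CCCC)C=C)
Why: Stille coupling of the aryl iodide with the vinylstannane runs under neutral conditions that spare the silylene and the free phenol.

**Step 15**
Reactants: 17 (2Z)-5-[(1R,3R)-1,3-dimethyl-2-methylidenecyclohexyl]-3-methylpent-2-en-1-yl methyl carbonate; 23 2,2-di-tert-butyl-4-ethenyl-6-methoxy-1,3,2-benzodioxasilol-5-ol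
Product: 24 2,2-di-tert-butyl-4-ethenyl-6-methoxy-5-{[(3S)-5-[(1R,3R)-1,3-dimethyl-2-methylidenecyclohexyl]-3-methylpent-1-en-3-yl]oxy}-1,3,2-benzodioxasilole
Conditions: Pd2(dba)3·CHCl3 (cat.), N,N′-(cyclohexane-1,2-diyl)bis[2-(diphenylphosphanyl)benzamide] (cat., enantiomer giving 3S), CH2Cl2, rt
Reagents that add atoms: none
Why: Palladium-catalysed asymmetric allylic alkylation (Tsuji–Trost etherification): ionisation of the carbonate gives a π-allyl complex and the phenoxide attacks its more substituted terminus inside the chiral pocket, giving the branched tertiary aryl ether with the 3S centre under catalyst control.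

**Step 16**
Reactants: 24 2,2-di-tert-butyl-4-ethenyl-6-methoxy-5-{[(3S)-5-[(1R,3R)-1,3-dimethyl-2-methylidenecyclohexyl]-3-methylpent-1-en-3-yl]oxy}-1,3,2-benzodioxasilole
Product: 25 5,6-O-(di-tert-butylsilanediyl) ether of (2S)-2-{2-[(1R,3R)-1,3-dimethyl-2-methylidenecyclohexyl]ethyl}-8-methoxy-2-methyl-2H-chromene-5,6-diol
Conditions: second-generation Grubbs catalyst (cat.), CH2Cl2, 40 °C
Reagents that add atoms: none
Why: Ring-closing metathesis between the styrene and the tertiary allylic ethenyl group closes the six-membered 2H-pyran ring; the hindered exocyclic 1,1-disubstituted alkene does not take part.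

**Step 17**
Reactants: 25 5,6-O-(di-tert-butylsilanediyl) ether of the target
Product: 26 (2S)-2-{2-[(1R,3R)-1,3-dimethyl-2-methylidenecyclohexyl]ethyl}-8-methoxy-2-methyl-2H-chromene-5,6-diol
Conditions: HF·pyridine, pyridine, THF, 0 °C, Ar; degassed aq. Na2S2O4 work-up
Reagents that add atoms: none
Why: Fluoride-mediated desilylation cleaves the cyclic silylene and frees the catechol under mild, non-oxidising conditions that leave the chromene and the exocyclic alkene untouched.

**Compound list**
1 | hept-1-en-6-yne | C=CCCCC#C | starting material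
2 | [(1E)-2-methylhepta-1,6-dien-1-yl]dimethylalumane (not isolated) | C[Al](C)/C=C(\C)CCCC=C | intermediate
3 | (2E)-3-methylocta-2,7-dien-1-ol | OC/C=C(\C)CCCC=C | intermediate
4 | (2E,7R)-3-methyl-7-(4,4,5,5-tetramethyl-1,3,2-dioxaborolan-2-yl)oct-2-en-1-ol | OC/C=C(\C)CCC[C@@H](C)B1OC(C)(C)C(C)(C)O1 | intermediate
5 | diethyl (2E,7R)-3-methyl-7-(4,4,5,5-tetramethyl-1,3,2-dioxaborolan-2-yl)oct-2-en-1-yl phosphate | CCOP(=O)(OCC)OC/C=C(\C)CCC[C@@H](C)B1OC(C)(C)C(C)(C)O1 | intermediate
6 | trimethyl[(3R,7R)-3-ethenyl-3-methyl-7-(4,4,5,5-tetramethyl-1,3,2-dioxaborolan-2-yl)oct-1-en-2-yl]silane | C=C([Si](C)(C)C)[C@@](C)(C=C)CCC[C@@H](C)B1OC(C)(C)C(C)(C)O1 | intermediate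
7 | 2-[(2R,6R)-6-ethenyl-7-iodo-6-methyloct-7-en-2-yl]-4,4,5,5-tetramethyl-1,3,2-dioxaborolane | C=C(I)[C@@](C)(C=C)CCC[C@@H](C)B1OC(C)(C)C(C)(C)O1 | intermediate
8 | [(3R,7R)-3-ethenyl-3-methyl-7-(4,4,5,5-tetramethyl-1,3,2-dioxaborolan-2-yl)oct-1-en-2-yl]lithium (not isolated) | [Li]C(=C)[C@@](C)(C=C)CCC[C@@H](C)B1OC(C)(C)C(C)(C)O1 | intermediate
9 | lithium (3R,7R)-3-ethenyl-3,7-dimethyl-2-methylidene-1,1-(pinacolato)borepan-1-uide, spiro cyclic alkenyl boronate (not isolated) | [Li+].C=C1[B-]2(OC(C)(C)C(C)(C)O2)[C@H](C)CCC[C@]1(C)C=C | intermediate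
10 | 2-[(2R,6R)-2-ethenyl-1-(iodomethyl)-2,6-dimethylcyclohexyl]-4,4,5,5-tetramethyl-1,3,2-dioxaborolane, either configuration at C1 (not isolated) | ICC1(B2OC(C)(C)C(C)(C)O2)[C@H](C)CCC[C@]1(C)C=C | intermediate
11 | (1R,3R)-1-ethenyl-1,3-dimethyl-2-methylidenecyclohexane | C=C1[C@H](C)CCC[C@]1(C)C=C | intermediate
12 | but-2-yn-1-ol | CC#CCO | starting material
13 | sodium 2,2-bis(2-methoxyethoxy)-3-methyl-2,5-dihydro-1,2-oxaluminol-2-uide (not isolated) | CC1=CCO[Al-]1(OCCOC)OCCOC.[Na+] | intermediate
14 | (2Z)-3-iodobut-2-en-1-ol | OC/C=C(/C)I | intermediate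
15 | 9-{2-[(1S,3R)-1,3-dimethyl-2-methylidenecyclohexyl]ethyl}-9-borabicyclo[3.3.1]nonane (not isolated) | C=C1[C@H](C)CCC[C@]1(C)CCB1C2CCCC1CCC2 | intermediate
16 | (2Z)-5-[(1R,3R)-1,3-dimethyl-2-methylidenecyclohexyl]-3-methylpent-2-en-1-ol | C=C1[C@H](C)CCC[C@]1(C)CC/C(C)=C\CO | intermediate
17 | (2Z)-5-[(1R,3R)-1,3-dimethyl-2-methylidenecyclohexyl]-3-methylpent-2-en-1-yl methyl carbonate | C=C1[C@H](C)CCC[C@]1(C)CC/C(C)=C\COC(=O)OC | intermediate
18 | 2-methoxy-1,4-benzoquinone | COC1=CC(=O)C=CC1=O | starting material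
19 | 5-methoxybenzene-1,2,4-triyl triacetate | COc1cc(OC(C)=O)c(OC(C)=O)cc1OC(C)=O | intermediate
20 | 5-methoxybenzene-1,2,4-triol | COc1cc(O)c(O)cc1O | intermediate
21 | 2,2-di-tert-butyl-6-methoxy-1,3,2-benzodioxasilol-5-ol | COc1cc2O[Si](C(C)(C)C)(C(C)(C)C)Oc2cc1O | intermediate
22 | 2,2-di-tert-butyl-4-iodo-6-methoxy-1,3,2-benzodioxasilol-5-ol | COc1cc2O[Si](C(C)(C)C)(C(C)(C)C)Oc2c(I)c1O | intermediate
23 | 2,2-di-tert-butyl-4-ethenyl-6-methoxy-1,3,2-benzodioxasilol-5-ol | COc1cc2O[Si](C(C)(C)C)(C(C)(C)C)Oc2c(C=C)c1O | intermediate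
24 | 2,2-di-tert-butyl-4-ethenyl-6-methoxy-5-{[(3S)-5-[(1R,3R)-1,3-dimethyl-2-methylidenecyclohexyl]-3-methylpent-1-en-3-yl]oxy}-1,3,2-benzodioxasilole | C=C1[C@H](C)CCC[C@]1(C)CC[C@@](C)(C=C)Oc1c(OC)cc2O[Si](C(C)(C)C)(C(C)(C)C)Oc2c1C=C | intermediate
25 | 5,6-O-(di-tert-butylsilanediyl) ether of (2S)-2-{2-[(1R,3R)-1,3-dimethyl-2-methylidenecyclohexyl]ethyl}-8-methoxy-2-methyl-2H-chromene-5,6-diol | C=C1[C@H](C)CCC[C@]1(C)CC[C@@]1(C)C=Cc2c3O[Si](C(C)(C)C)(C(C)(C)C)Oc3cc(OC)c2O1 | intermediate
26 | (2S)-2-{2-[(1R,3R)-1,3-dimethyl-2-methylidenecyclohexyl]ethyl}-8-methoxy-2-methyl-2H-chromene-5,6-diol | C=C1[C@H](C)CCC[C@]1(C)CC[C@@]1(C)C=Cc2c(O)c(O)cc(OC)c2O1 | target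

**Totals and risks**
Total step count: 17. Longest linear sequence: 11 (steps 1–6, 8, 9, 15–17).

Step 6 (new method). What may go wrong: t-BuLi adds to boron before the iodine–lithium exchange, the seven-membered ate complex oligomerises instead of closing, or the 1,2-shift is outrun by protonation of the alkenyl–boron bond. The fallback sets out from dienol 3 and comes back at 11, forming the same ring bond by palladium-hydride chemistry. Dienol 3 is phosphorylated (ClP(O)(OEt)2, Et3N) to diethyl (2E)-3-methylocta-2,7-dien-1-yl phosphate F1. NHC–copper allylic substitution with i-Bu2Al–C≡C–SiMe3 gives trimethyl[(3R)-3-ethenyl-3-methyloct-7-en-1-yn-1-yl]silane F2, and K2CO3 in MeOH gives (3R)-3-ethenyl-3-methyloct-7-en-1-yne F3. Reductive cyclisation of this 1,7-enyne (Pd2(dba)3·CHCl3, AcOH, Et3SiH) proceeds by hydropalladation of the alkyne, 6-exo carbopalladation of the terminal alkene and silane reduction, and gives 11. In this fallback the methyl-bearing centre is under substrate control only, so (1R,3S)-1-ethenyl-1,3-dimethyl-2-methylidenecyclohexane F4 should form alongside and would have to be removed on AgNO3-impregnated silica.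

Step 4. What may go wrong: slow transfer of the bulky 1-silylvinyl group, so that isobutyl transfer or direct (linear) substitution competes and facial control erodes. The fallback sets out from 5 and comes back at 7, using a slim alkynyl nucleophile and building the iodoalkene afterwards. NHC–copper allylic substitution of 5 with i-Bu2Al–C≡C–SiMe3 gives trimethyl[(3R,7R)-3-ethenyl-3-methyl-7-(4,4,5,5-tetramethyl-1,3,2-dioxaborolan-2-yl)oct-1-yn-1-yl]silane F5. K2CO3 in MeOH gives 2-[(2R,6R)-6-ethenyl-6-methyloct-7-yn-2-yl]-4,4,5,5-tetramethyl-1,3,2-dioxaborolane F6. Markovnikov iodoboration with 9-iodo-9-borabicyclo[3.3.1]nonane followed by protonolysis with AcOH then gives 7.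

Step 15. What may go wrong: the 2,6-disubstituted phenoxide attacks the unsubstituted allyl terminus (linear ether) or attacks with incomplete facial control. The fallback sets out from 16 and 21 and comes back at 25, replacing the catalytic etherification and the metathesis by the classical phenol–enal chromene synthesis. Alcohol 16 is oxidised with MnO2 to (2Z)-5-[(1R,3R)-1,3-dimethyl-2-methylidenecyclohexyl]-3-methylpent-2-enal F7. Condensation of F7 with phenol 21 (ethylenediammonium diacetate, toluene, reflux; ortho-alkylation, dehydration to the ortho-quinone methide, oxa-6π electrocyclisation) gives 25. This gives up catalyst control at chromene C2, so the (2R)-epimer of 25 F8 forms alongside and would be removed by preparative HPLC.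

**Further compounds**
F1 | step 6 | diethyl (2E)-3-methylocta-2,7-dien-1-yl phosphate | CCOP(=O)(OCC)OC/C=C(\C)CCCC=C
F2 | step 6 | trimethyl[(3R)-3-ethenyl-3-methyloct-7-en-1-yn-1-yl]silane | C[Si](C)(C)C#C[C@@](C)(C=C)CCCC=C
F3 | step 6 | (3R)-3-ethenyl-3-methyloct-7-en-1-yne | C#C[C@@](C)(C=C)CCCC=C
F4 | step 6 | (1R,3S)-1-ethenyl-1,3-dimethyl-2-methylidenecyclohexane | C=C1[C@@H](C)CCC[C@]1(C)C=C
F5 | step 4 | trimethyl[(3R,7R)-3-ethenyl-3-methyl-7-(4,4,5,5-tetramethyl-1,3,2-dioxaborolan-2-yl)oct-1-yn-1-yl]silane | C[Si](C)(C)C#C[C@@](C)(C=C)CCC[C@@H](C)B1OC(C)(C)C(C)(C)O1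
F6 | step 4 | 2-[(2R,6R)-6-ethenyl-6-methyloct-7-yn-2-yl]-4,4,5,5-tetramethyl-1,3,2-dioxaborolane | C#C[C@@](C)(C=C)CCC[C@@H](C)B1OC(C)(C)C(C)(C)O1
F7 | step 15 | (2Z)-5-[(1R,3R)-1,3-dimethyl-2-methylidenecyclohexyl]-3-methylpent-2-enal | C=C1[C@H](C)CCC[C@]1(C)CC/C(C)=C\C=O
F8 | step 15 | (2R)-epimer of 25 | C=C1[C@H](C)CCC[C@]1(C)CC[C@]1(C)C=Cc2c3O[Si](C(C)(C)C)(C(C)(C)C)Oc3cc(OC)c2O1
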